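Assumption: the five starting materials are bought as such, the two chiral ones as single enantiomers. C1–C15 are the germacrane locants of the target (lactone O on C8, C11–C13 the methylene‑lactone carbons, C14 the CH2OH carbon, C15 the CH2O‑acyl carbon).

**Retrosynthetic overview**
1. Target ⇐ side‑chain esterification at O15 and α‑methylenation (C13) of a protected trans‑fused bicyclic lactone.
2. Ten‑membered ring (ring A) ⇐ key step: radical ring closure C5–C6, in which a primary C6 radical (from an iodide) is captured at a preset (Z)‑alkenyl iodide on nickel, so the trans‑in‑ring C4=C5 geometry is carried over.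
3. Lactone (ring B) and C7 ⇐ iodine‑atom‑transfer radical 5‑exo cyclisation of the iodoacetate of the C8 allylic alcohol (C7–C11 bond; C8 controls C7; leaves the C6 iodide).
4. C8, C9, C10, C14 and the cis‑in‑ring C1=C10 alkene ⇐ (E)‑selective olefination of (S)‑5‑vinylbutyrolactone with a C1 aldehyde, then reduction of this relay lactone.
5. C4=C5 with C15 ⇐ copper‑catalysed anti‑carbomagnesiation/iodination of propargyl alcohol. Ring order: lactone first, carbocycle second.

**Route**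

Step 1
Reactants: 1 prop-2-yn-1-ol; 2 2-(2-bromoethyl)-1,3-dioxolane
Product: 5 (Z)-2-[2-(1,3-dioxolan-2-yl)ethyl]-3-iodoprop-2-en-1-ol, via Grignard reagent 3 (not isolated), via alkenylmagnesium alkoxide 4 (not isolated)
Conditions: 2 (2.5 equiv), Mg, THF, 30 °C; then 1, CuI (10 mol%), Et2O–THF, −10 °C → rt; then I2, −40 → 0 °C; NH4Cl/Na2S2O3 (aq)
Reagents that add atoms: iodine, II
Why: Copper‑catalysed anti‑carbomagnesiation of the propargylic alkoxide (Duboudin reaction) puts the alkyl group on the internal carbon and magnesium on the terminal carbon cis to CH2O in a five‑membered chelate, so iodinolysis gives the alkenyl iodide with I cis to CH2OH, which fixes the C4=C5 geometry.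

Step 2
Reactants: 5 (Z)-2-[2-(1,3-dioxolan-2-yl)ethyl]-3-iodoprop-2-en-1-ol
Product: 6 2-[(Z)-4-iodo-3-{[(4-methoxybenzyl)oxy]methyl}but-3-en-1-yl]-1,3-dioxolane
Conditions: NaH, 4-methoxybenzyl chloride, Bu4NI (cat.), THF–DMF, 0 °C → rt
Reagents that add atoms: 4-methoxybenzyl chloride, COc1ccc(CCl)cc1
Why: Williamson etherification masks O15 with a group that survives acid, hydride and base and is later removed oxidatively in the presence of the silyl ether.

Step 3
Reactants: 6 2-[(Z)-4-iodo-3-{[(4-methoxybenzyl)oxy]methyl}but-3-en-1-yl]-1,3-dioxolane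
Product: 7 (Z)-5-iodo-4-{[(4-methoxybenzyl)oxy]methyl}pent-4-enal
Conditions: HCl (1 M), THF–H2O, rt
Reagents that add atoms: water, O
Why: Acid‑catalysed acetal hydrolysis frees the C1 aldehyde while the benzyl‑type ether and the alkenyl iodide are inert.

Step 4
Reactants: 8 (S)-5-(hydroxymethyl)dihydrofuran-2(3H)-one
Product: 10 (S)-5-vinyldihydrofuran-2(3H)-one, via lactone aldehyde 9 (not isolated)
Conditions: (COCl)2, DMSO, CH2Cl2, −78 °C; Et3N; then Ph3P=CH2 (from Ph3PCH3Br and KN(SiMe3)2, THF, 3.5 equiv), −78 → 0 °C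
Reagents that add atoms: methylenetriphenylphosphorane, C=P(c1ccccc1)(c1ccccc1)c1ccccc1
Why: Swern oxidation followed by in‑situ Wittig methylenation converts CH2OH into the C7=C6 vinyl group without isolating the epimerisable α‑oxy aldehyde, so the stereocentre (future C8, S) is kept.

Step 5
Reactants: 10 (S)-5-vinyldihydrofuran-2(3H)-one; 7 (Z)-5-iodo-4-{[(4-methoxybenzyl)oxy]methyl}pent-4-enal
Product: 13 (5S,3E)-3-[(4Z)-5-iodo-4-{[(4-methoxybenzyl)oxy]methyl}pent-4-en-1-ylidene]-5-vinyldihydrofuran-2(3H)-one, via enol phosphate 11 (not isolated), via phosphonate anion 12 (not isolated)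
Conditions: LiN(iPr)2 (1.05 equiv), THF, −78 °C; ClP(O)(OEt)2, −78 → 0 °C; LiN(iPr)2 (2.0 equiv), −78 °C → rt; then 7, −78 °C → rt
Reagents that add atoms: none
Why: One‑flask enolate phosphorylation, 1,3‑phosphoryl migration (Wiemer) and Horner–Wadsworth–Emmons olefination give mainly the (E)‑alkylidene lactone (carbonyl trans to the chain, minor Z isomer removed by chromatography), which places C2 cis to C9 on the future C1=C10 bond.

Step 6
Reactants: 13 (5S,3E)-3-[(4Z)-5-iodo-4-{[(4-methoxybenzyl)oxy]methyl}pent-4-en-1-ylidene]-5-vinyldihydrofuran-2(3H)-one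
Product: 14 (3S,5E,9Z)-5-(hydroxymethyl)-10-iodo-9-{[(4-methoxybenzyl)oxy]methyl}deca-1,5,9-trien-3-ol
Conditions: iBu2AlH (4 equiv), CH2Cl2, −78 → 0 °C; KNaC4H4O6 (aq)
Reagents that add atoms: none
Why: 1,2‑Hydride reduction of the α‑alkylidene lactone opens the relay ring to the C14 primary allylic alcohol and the C8 secondary allylic alcohol without touching the alkenes, the alkenyl iodide or C8.

Step 7
Reactants: 14 (3S,5E,9Z)-5-(hydroxymethyl)-10-iodo-9-{[(4-methoxybenzyl)oxy]methyl}deca-1,5,9-trien-3-ol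
Product: 15 (3S,5E,9Z)-5-{[(tert-butyldimethylsilyl)oxy]methyl}-10-iodo-9-{[(4-methoxybenzyl)oxy]methyl}deca-1,5,9-trien-3-ol
Conditions: tert-butyldimethylsilyl chloride (1.05 equiv), imidazole, CH2Cl2, −20 → 0 °C
Reagents that add atoms: tert-butyldimethylsilyl chloride, CC(C)(C)[Si](C)(C)Cl
Why: Sterically controlled silylation takes the primary C14 hydroxyl and leaves the secondary C8 hydroxyl free for acylation.

Step 8
Reactants: 15 (3S,5E,9Z)-5-{[(tert-butyldimethylsilyl)oxy]methyl}-10-iodo-9-{[(4-methoxybenzyl)oxy]methyl}deca-1,5,9-trien-3-ol; 16 iodoacetic acid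
Product: 17 (3S,5E,9Z)-5-{[(tert-butyldimethylsilyl)oxy]methyl}-10-iodo-9-{[(4-methoxybenzyl)oxy]methyl}deca-1,5,9-trien-3-yl 2-iodoacetate
Conditions: 16, N,N'-dicyclohexylcarbodiimide, 4-(dimethylamino)pyridine (5 mol%), CH2Cl2, 0 °C, dark
Reagents that add atoms: none
Why: Steglich esterification of the C8 alcohol installs C11 and C12 together with the radical precursor, with retention at C8.

Step 9
Reactants: 17 (3S,5E,9Z)-5-{[(tert-butyldimethylsilyl)oxy]methyl}-10-iodo-9-{[(4-methoxybenzyl)oxy]methyl}deca-1,5,9-trien-3-yl 2-iodoacetate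
Product: 18 (4R,5S)-5-[(2E,6Z)-2-{[(tert-butyldimethylsilyl)oxy]methyl}-7-iodo-6-{[(4-methoxybenzyl)oxy]methyl}hepta-2,6-dien-1-yl]-4-(iodomethyl)dihydrofuran-2(3H)-one
Conditions: dilauroyl peroxide (15 mol%, portionwise), PhH (5 mM), 80 °C
Reagents that add atoms: none
Why: Iodine‑atom‑transfer radical cyclisation (Curran type): the α‑ester radical closes 5‑exo onto the vinyl group through a chair‑like transition state with the C8 side chain pseudo‑equatorial, giving the 4,5‑trans lactone (C7 R, minor cis isomer separated), and the primary C6 radical takes iodine from 17 to carry the chain.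

Step 10
Reactants: 18 (4R,5S)-5-[(2E,6Z)-2-{[(tert-butyldimethylsilyl)oxy]methyl}-7-iodo-6-{[(4-methoxybenzyl)oxy]methyl}hepta-2,6-dien-1-yl]-4-(iodomethyl)dihydrofuran-2(3H)-one
Product: 19 (3aR,5Z,9E,11aS)-10-{[(tert-butyldimethylsilyl)oxy]methyl}-6-{[(4-methoxybenzyl)oxy]methyl}-3a,4,7,8,11,11a-hexahydrocyclodeca[b]furan-2(3H)-one
Conditions: NiBr2(dme) (20 mol%), 4,4'-di-tert-butyl-2,2'-bipyridine (24 mol%), Mn powder (3 equiv), NaI (0.5 equiv), DMA, 40 °C, syringe‑pump addition of 18 (final 2 mM)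
Reagents that add atoms: none
Why: Proposed new method: intramolecular version of the nickel‑catalysed reductive alkyl–alkenyl cross‑electrophile coupling (closest known type: intermolecular alkyl iodide/alkenyl halide radical cross‑coupling and nickel‑mediated reductive ring closures), in which zerovalent nickel inserts into the alkenyl C–I bond, the primary C6 radical formed by iodine‑atom abstraction at monovalent nickel is captured by the alkenylnickel and reductive elimination closes the ten‑membered ring at C5–C6 with retention of the alkenyl geometry (C3 trans to C6); no stereocentre is formed.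

Step 11
Reactants: 19 (3aR,5Z,9E,11aS)-10-{[(tert-butyldimethylsilyl)oxy]methyl}-6-{[(4-methoxybenzyl)oxy]methyl}-3a,4,7,8,11,11a-hexahydrocyclodeca[b]furan-2(3H)-one
Product: 22 (3aR,5Z,9E,11aS)-10-{[(tert-butyldimethylsilyl)oxy]methyl}-6-{[(4-methoxybenzyl)oxy]methyl}-3-methylidene-3a,4,7,8,11,11a-hexahydrocyclodeca[b]furan-2(3H)-one, via Mannich base 20 (not isolated), via ammonium iodide 21 (not isolated)
Conditions: LiN(SiMe3)2, THF, −78 °C; Me2N=CH2 iodide, −78 °C → rt; then MeI, MeOH, rt; then NaHCO3 (aq), CH2Cl2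
Reagents that add atoms: N,N-dimethylmethyleneiminium iodide (Eschenmoser's salt), C=[N+](C)C.[I-]
Why: Lactone enolate aminomethylation, N‑quaternisation and E1cB elimination (Eschenmoser methylenation) install C13; C7 and C8 are not enolisable and are untouched.

Step 12
Reactants: 22 (3aR,5Z,9E,11aS)-10-{[(tert-butyldimethylsilyl)oxy]methyl}-6-{[(4-methoxybenzyl)oxy]methyl}-3-methylidene-3a,4,7,8,11,11a-hexahydrocyclodeca[b]furan-2(3H)-one
Product: 23 (3aR,5Z,9E,11aS)-10-{[(tert-butyldimethylsilyl)oxy]methyl}-6-(hydroxymethyl)-3-methylidene-3a,4,7,8,11,11a-hexahydrocyclodeca[b]furan-2(3H)-one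
Conditions: 2,3-dichloro-5,6-dicyano-1,4-benzoquinone, CH2Cl2–pH 7 buffer, 0 °C
Reagents that add atoms: none
Why: Oxidative cleavage of the 4‑methoxybenzyl ether frees only O15, leaving the silyl ether at O14 and the methylene lactone intact.

Step 13
Reactants: 23 (3aR,5Z,9E,11aS)-10-{[(tert-butyldimethylsilyl)oxy]methyl}-6-(hydroxymethyl)-3-methylidene-3a,4,7,8,11,11a-hexahydrocyclodeca[b]furan-2(3H)-one; 24 (R)-3-chloro-2-hydroxy-2-methylpropanoic acid
Product: 25 [(3aR,5Z,9E,11aS)-10-{[(tert-butyldimethylsilyl)oxy]methyl}-3-methylidene-2-oxo-2,3,3a,4,7,8,11,11a-octahydrocyclodeca[b]furan-6-yl]methyl (2R)-3-chloro-2-hydroxy-2-methylpropanoate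
Conditions: 24, 1-ethyl-3-(3-dimethylaminopropyl)carbodiimide hydrochloride, 4-(dimethylamino)pyridine (10 mol%), CH2Cl2, 0 °C → rt
Reagents that add atoms: none
Why: Carbodiimide (Steglich‑type) esterification of the only free primary alcohol; the tertiary hydroxyl of the acid is too hindered to compete and its quaternary stereocentre cannot epimerise.

Step 14
Reactants: 25 [(3aR,5Z,9E,11aS)-10-{[(tert-butyldimethylsilyl)oxy]methyl}-3-methylidene-2-oxo-2,3,3a,4,7,8,11,11a-octahydrocyclodeca[b]furan-6-yl]methyl (2R)-3-chloro-2-hydroxy-2-methylpropanoate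
Product: 26 [(3aR,5Z,9E,11aS)-10-(hydroxymethyl)-3-methylidene-2-oxo-2,3,3a,4,7,8,11,11a-octahydrocyclodeca[b]furan-6-yl]methyl (2R)-3-chloro-2-hydroxy-2-methylpropanoate
Conditions: HF·pyridine, THF–pyridine, 0 °C → rt
Reagents that add atoms: none
Why: Acidic fluoride desilylation frees O14 without base, so the chlorohydrin ester (no epoxide closure, no acyl migration) and the methylene lactone survive.

**Compound list**
1 | prop-2-yn-1-ol | C#CCO | starting material
2 | 2-(2-bromoethyl)-1,3-dioxolane | BrCCC1OCCO1 | starting material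
3 | [2-(1,3-dioxolan-2-yl)ethyl]magnesium bromide | Br[Mg]CCC1OCCO1 | intermediate
4 | bromomagnesium (Z)-3-(bromomagnesio)-2-[2-(1,3-dioxolan-2-yl)ethyl]prop-2-en-1-olate (Mg cis to CH2O) | Br[Mg]OC/C(CCC1OCCO1)=C\[Mg]Br | intermediate
5 | (Z)-2-[2-(1,3-dioxolan-2-yl)ethyl]-3-iodoprop-2-en-1-ol (I cis to CH2OH) | OC/C(CCC1OCCO1)=C\I | intermediate
6 | 2-[(Z)-4-iodo-3-{[(4-methoxybenzyl)oxy]methyl}but-3-en-1-yl]-1,3-dioxolane | COc1ccc(COC/C(CCC2OCCO2)=C\I)cc1 | intermediate
7 | (Z)-5-iodo-4-{[(4-methoxybenzyl)oxy]methyl}pent-4-enal | COc1ccc(COC/C(CCC=O)=C\I)cc1 | intermediate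
8 | (S)-5-(hydroxymethyl)dihydrofuran-2(3H)-one | OC[C@@H]1CCC(=O)O1 | starting material
9 | (S)-5-oxotetrahydrofuran-2-carbaldehyde | O=C[C@@H]1CCC(=O)O1 | intermediate
10 | (S)-5-vinyldihydrofuran-2(3H)-one | C=C[C@@H]1CCC(=O)O1 | intermediate
11 | diethyl (S)-5-vinyl-4,5-dihydrofuran-2-yl phosphate | C=C[C@@H]1CC=C(OP(=O)(OCC)OCC)O1 | intermediate
12 | lithium enolate of diethyl [(5S)-2-oxo-5-vinyltetrahydrofuran-3-yl]phosphonate | C=C[C@@H]1CC(P(=O)(OCC)OCC)=C([O-])O1.[Li+] | intermediate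
13 | (5S,3E)-3-[(4Z)-5-iodo-4-{[(4-methoxybenzyl)oxy]methyl}pent-4-en-1-ylidene]-5-vinyldihydrofuran-2(3H)-one | C=C[C@@H]1C/C(=C\CC/C(COCc2ccc(OC)cc2)=C/I)C(=O)O1 | intermediate
14 | (3S,5E,9Z)-5-(hydroxymethyl)-10-iodo-9-{[(4-methoxybenzyl)oxy]methyl}deca-1,5,9-trien-3-ol | C=C[C@@H](O)C/C(CO)=C\CC/C(COCc1ccc(OC)cc1)=C/I | intermediate
15 | (3S,5E,9Z)-5-{[(tert-butyldimethylsilyl)oxy]methyl}-10-iodo-9-{[(4-methoxybenzyl)oxy]methyl}deca-1,5,9-trien-3-ol | C=C[C@@H](O)C/C(CO[Si](C)(C)C(C)(C)C)=C\CC/C(COCc1ccc(OC)cc1)=C/I | intermediate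
16 | iodoacetic acid | OC(=O)CI | starting material
17 | (3S,5E,9Z)-5-{[(tert-butyldimethylsilyl)oxy]methyl}-10-iodo-9-{[(4-methoxybenzyl)oxy]methyl}deca-1,5,9-trien-3-yl 2-iodoacetate | C=C[C@@H](OC(=O)CI)C/C(CO[Si](C)(C)C(C)(C)C)=C\CC/C(COCc1ccc(OC)cc1)=C/I | intermediate
18 | (4R,5S)-5-[(2E,6Z)-2-{[(tert-butyldimethylsilyl)oxy]methyl}-7-iodo-6-{[(4-methoxybenzyl)oxy]methyl}hepta-2,6-dien-1-yl]-4-(iodomethyl)dihydrofuran-2(3H)-one (4,5-trans) | O=C1C[C@@H](CI)[C@H](C/C(CO[Si](C)(C)C(C)(C)C)=C\CC/C(COCc2ccc(OC)cc2)=C/I)O1 | intermediate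
19 | (3aR,5Z,9E,11aS)-10-{[(tert-butyldimethylsilyl)oxy]methyl}-6-{[(4-methoxybenzyl)oxy]methyl}-3a,4,7,8,11,11a-hexahydrocyclodeca[b]furan-2(3H)-one (trans-fused; C5=C6 trans in the ring, C9=C10 cis in the ring) | C1C(=O)O[C@H]2C/C(CO[Si](C)(C)C(C)(C)C)=C\CC/C(COCc3ccc(OC)cc3)=C/C[C@H]12 | intermediate
20 | 3-[(dimethylamino)methyl] derivative of 19 (C3 epimers) | CN(C)CC1C(=O)O[C@H]2C/C(CO[Si](C)(C)C(C)(C)C)=C\CC/C(COCc3ccc(OC)cc3)=C/C[C@H]12 | intermediate
21 | 3-[(trimethylammonio)methyl] derivative of 19, iodide (C3 epimers) | C[N+](C)(C)CC1C(=O)O[C@H]2C/C(CO[Si](C)(C)C(C)(C)C)=C\CC/C(COCc3ccc(OC)cc3)=C/C[C@H]12.[I-] | intermediate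
22 | (3aR,5Z,9E,11aS)-10-{[(tert-butyldimethylsilyl)oxy]methyl}-6-{[(4-methoxybenzyl)oxy]methyl}-3-methylidene-3a,4,7,8,11,11a-hexahydrocyclodeca[b]furan-2(3H)-one | C=C1C(=O)O[C@H]2C/C(CO[Si](C)(C)C(C)(C)C)=C\CC/C(COCc3ccc(OC)cc3)=C/C[C@H]12 | intermediate
23 | (3aR,5Z,9E,11aS)-10-{[(tert-butyldimethylsilyl)oxy]methyl}-6-(hydroxymethyl)-3-methylidene-3a,4,7,8,11,11a-hexahydrocyclodeca[b]furan-2(3H)-one | C=C1C(=O)O[C@H]2C/C(CO[Si](C)(C)C(C)(C)C)=C\CC/C(CO)=C/C[C@H]12 | intermediate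
24 | (R)-3-chloro-2-hydroxy-2-methylpropanoic acid | OC(=O)[C@@](C)(O)CCl | starting material
25 | [(3aR,5Z,9E,11aS)-10-{[(tert-butyldimethylsilyl)oxy]methyl}-3-methylidene-2-oxo-2,3,3a,4,7,8,11,11a-octahydrocyclodeca[b]furan-6-yl]methyl (2R)-3-chloro-2-hydroxy-2-methylpropanoate | C=C1C(=O)O[C@H]2C/C(CO[Si](C)(C)C(C)(C)C)=C\CC/C(COC(=O)[C@@](C)(O)CCl)=C/C[C@H]12 | intermediate
26 | [(3aR,5Z,9E,11aS)-10-(hydroxymethyl)-3-methylidene-2-oxo-2,3,3a,4,7,8,11,11a-octahydrocyclodeca[b]furan-6-yl]methyl (2R)-3-chloro-2-hydroxy-2-methylpropanoate | C=C1C(=O)O[C@H]2C/C(CO)=C\CC/C(COC(=O)[C@@](C)(O)CCl)=C/C[C@H]12 | target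

**Totals and risks**
Total step count: 14. Longest linear sequence: 13 (steps 1–3, then 5–14; step 4 is a one‑step side branch).

Steps most likely to fail:

Step 10 (radical ring closure). An intramolecular alkyl–alkenyl reductive coupling to a ten‑membered ring with a trans ring alkene has no direct precedent; dimerisation, hydrodehalogenation and β‑hydride loss can compete. Fallback, setting out from 18: zinc dust with LiCl in THF inserts only into the primary C–I bond to give the alkylzinc iodide F1. Slow addition of F1 to Pd(PPh3)4 in THF at 50 °C closes the same C5–C6 bond by an intramolecular Negishi coupling with retention at the alkenyl iodide. This comes back to the route at 19.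

Step 9 (atom‑transfer cyclisation). The ester rotamer needed for 5‑exo closure is the minor one, and a 7‑endo attack on the C1=C10 alkene or a poor trans/cis ratio could lower the yield. Fallback, setting out from 15: acryloyl chloride and Et3N give the acrylate F2. Ring‑closing metathesis with second‑generation Grubbs catalyst (H2IMes)(PCy3)Cl2Ru=CHPh in CH2Cl2 at 40 °C gives the butenolide F3. Photocatalytic addition of the hydroxymethyl radical from methanol ((Bu4N)4W10O32, 390 nm) anti to the C8 side chain gives the trans hydroxymethyl lactone F4, in which C6 now comes from methanol. I2, PPh3 and imidazole convert F4 into the iodide, which comes back to the route at 18.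

Step 5 (olefination). The one‑flask phosphonate olefination may give too much of the (Z)‑alkylidene lactone, or residual amide base may attack the aldehyde or the alkenyl iodide. Fallback, setting out from 10 and 7: aldol addition of the lithium enolate of 10 to 7 at −78 °C gives the β‑hydroxy lactone F5 (diastereomer mixture). MsCl and Et3N convert it into the mesylate F6, and DBU‑mediated E1cB elimination gives the thermodynamically preferred (E)‑alkylidene lactone. This comes back to the route at 13.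

**Further compounds**
F1 | step 10 | {[(3R,2S)-2-[(2E,6Z)-2-{[(tert-butyldimethylsilyl)oxy]methyl}-7-iodo-6-{[(4-methoxybenzyl)oxy]methyl}hepta-2,6-dien-1-yl]-5-oxotetrahydrofuran-3-yl]methyl}zinc iodide | O=C1C[C@@H](C[Zn]I)[C@H](C/C(CO[Si](C)(C)C(C)(C)C)=C\CC/C(COCc2ccc(OC)cc2)=C/I)O1
F2 | step 9 | (3S,5E,9Z)-5-{[(tert-butyldimethylsilyl)oxy]methyl}-10-iodo-9-{[(4-methoxybenzyl)oxy]methyl}deca-1,5,9-trien-3-yl acrylate | C=CC(=O)O[C@H](C=C)C/C(CO[Si](C)(C)C(C)(C)C)=C\CC/C(COCc1ccc(OC)cc1)=C/I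
F3 | step 9 | (S)-5-[(2E,6Z)-2-{[(tert-butyldimethylsilyl)oxy]methyl}-7-iodo-6-{[(4-methoxybenzyl)oxy]methyl}hepta-2,6-dien-1-yl]furan-2(5H)-one | O=C1C=C[C@H](C/C(CO[Si](C)(C)C(C)(C)C)=C\CC/C(COCc2ccc(OC)cc2)=C/I)O1
F4 | step 9 | (4S,5S)-5-[(2E,6Z)-2-{[(tert-butyldimethylsilyl)oxy]methyl}-7-iodo-6-{[(4-methoxybenzyl)oxy]methyl}hepta-2,6-dien-1-yl]-4-(hydroxymethyl)dihydrofuran-2(3H)-one (4,5-trans) | O=C1C[C@@H](CO)[C@H](C/C(CO[Si](C)(C)C(C)(C)C)=C\CC/C(COCc2ccc(OC)cc2)=C/I)O1
F5 | step 5 | (5S)-3-[(4Z)-1-hydroxy-5-iodo-4-{[(4-methoxybenzyl)oxy]methyl}pent-4-en-1-yl]-5-vinyldihydrofuran-2(3H)-one (diastereomer mixture) | C=C[C@@H]1CC(C(O)CC/C(COCc2ccc(OC)cc2)=C/I)C(=O)O1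
F6 | step 5 | (4Z)-5-iodo-4-{[(4-methoxybenzyl)oxy]methyl}-1-[(5S)-2-oxo-5-vinyltetrahydrofuran-3-yl]pent-4-en-1-yl methanesulfonate (diastereomer mixture) | C=C[C@@H]1CC(C(OS(C)(=O)=O)CC/C(COCc2ccc(OC)cc2)=C/I)C(=O)O1
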